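Assumptions: CIP analysis of the SMILES gives (R) at the carbinol, with 13 CH2 groups between the carbinol carbon and ring A. (S)-2-(4-fluorophenyl)oxirane (≥98% ee) is taken as a catalogue chiral building block.

## Retrosynthetic overview
1. The 22-membered ring is the only ring formed, and it closes last. The bond made is the diaryl ether C4(ring B)–O(ring A), by visible-light, phenoxyl-radical-enabled displacement of fluoride in an unprotected seco-fluoride.
2. All four phenolic C–O bonds come from a fourfold Ir C–H borylation of 1-(4-fluorophenyl)-14-phenyltetradecan-1-ol, then oxidation in the same flask. The fluorine steers ring B and sterics steer ring A.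
3. The C2–C3 bond comes from Cu-catalysed opening of the purchased (S)-aryl epoxide at its CH2 terminus. The stereogenic C–O bond is never broken.
4. The C12 arm comes from PhMgBr and 1,12-dibromododecane. Both benzene rings are bought.

## Route

**Step 1**
Reactants: 1 phenylmagnesium bromide; 2 1,12-dibromododecane
Product: 3 (12-bromododecyl)benzene
Conditions: 2 (3 equiv), Li2CuCl4 (3 mol %), THF, 0 °C → rt; excess 2 recovered
Reagents that add atoms: none (all atoms come from 1 and 2)
Why: This is a Kochi–Tamura Cu-catalysed Grignard/primary alkyl bromide cross-coupling, and the threefold excess of the symmetric dibromide holds it at mono-substitution.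

**Step 2**
Reactants: 3 (12-bromododecyl)benzene; 4 (S)-2-(4-fluorophenyl)oxirane
Product: 5 (R)-1-(4-fluorophenyl)-14-phenyltetradecan-1-ol
Conditions: 3 (1.2 equiv), Mg, THF, 45 °C; then CuI (10 mol %), 4, THF, −40 → 0 °C; aq NH4Cl
Reagents that add atoms: none (all atoms come from 3 and 4)
Why: This is a Cu(I)-catalysed SN2 epoxide opening by a primary alkyl Grignard at the unhindered CH2, so the benzylic C–O bond of 4 is untouched, the bought configuration is retained (S→R is only a CIP priority change), and Ar–F is inert.

**Step 3**
Reactants: 5 (R)-1-(4-fluorophenyl)-14-phenyltetradecan-1-ol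
Product: 6 (R)-pentaboryl intermediate. This is the O-Bpin ether of 5 carrying C-Bpin at C3 and C5 of the fluoroarene (both flanking F) and at C3' and C5' of the terminal phenyl ring. It is used crude in the same flask.
Conditions: HBpin (1.2 equiv), B2pin2 (3.5 equiv), [Ir(OMe)(cod)]2 (4 mol %), tmphen (8 mol %), THF, 80 °C, 24 h; cool to 0 °C, no work-up
Reagents that add atoms: bis(pinacolato)diboron, CC1(C)OB(OC1(C)C)B1OC(C)(C)C(C)(C)O1; pinacolborane, CC1(C)OBOC1(C)C
Why: This is a sterically governed Ir-catalysed aromatic C–H borylation in which HBpin first caps the alcohol as O-Bpin, ring B can react only at the two C–H bonds next to the small F, ring A funnels through the meta-monoboronate to the 3,5-diboronate (the para-monoboryl dead end, about one third, is carried on and removed after Step 4), and the stereocentre is not involved.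

**Step 4** (same flask as Step 3)
Reactants: 6 (R)-pentaboryl intermediate
Product: 7 (R)-2-fluoro-5-[14-(3,5-dihydroxyphenyl)-1-hydroxytetradecyl]benzene-1,3-diol
Conditions: 30% H2O2, 2 M NaOH, THF, 0 °C, 1 h; Na2S2O3, NaH2PO4 work-up; chromatography
Reagents that add atoms: hydrogen peroxide, OO (the four phenolic O atoms)
Why: This is a boronate ipso-oxidation (1,2-aryl shift from B to O in the hydroperoxide ate complex) that turns each C–B into C–OH at the same position, while the O–Bpin ether hydrolyses at the O–B bond so the carbinol C–O bond and the (R) configuration are kept, Ar–F is inert at 0 °C, and the less polar para-hydroxy triphenol by-product is separated on silica.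

**Step 5** (key step)
Reactants: 7 (R)-2-fluoro-5-[14-(3,5-dihydroxyphenyl)-1-hydroxytetradecyl]benzene-1,3-diol
Product: 8 gravicycle, (R)
Conditions: [Ir(dF(CF3)ppy)2(dtbbpy)]PF6 (2 mol %), K3PO4 (3 equiv), 4 Å MS, degassed MeCN–DMSO 9:1, 7 added over 12 h (final 1 mM), 450 nm LEDs, 45 °C, Ar, 24 h; pH 6 buffer work-up
Reagents that add atoms: none (HF is lost)
Why: Proposed new method: a visible-light, redox-neutral, phenoxyl-radical-enabled SNAr macro-etherification. Excited Ir(III), with phosphate as the proton acceptor, converts a phenol of 7 into a phenoxyl radical; in the redox tautomer with the radical on ring B, the O• group (an electron-withdrawing group far stronger than NO2) sits ortho to C4–F and makes that carbon electrophilic. One of the two equivalent ring-A phenoxides adds ipso, and fluoride, H-bonded to the flanking OH and trapped as KF, leaves irreversibly. The product phenoxyl radical is then reduced by Ir(II), or by a further phenoxide of 7 in a chain-propagating step. No terminal oxidant is present, so ordinary oxidative phenol couplings at C–H sites cannot turn over and F-displacement is the only productive exit. The position of F fixes the regiochemistry, the ring-B and carbinol OH groups cannot reach C4 intramolecularly, and dilution suppresses oligomers. The carbinol carbon is meta to both radical-bearing oxygens, so no quinone methide can form and the configuration is kept. The closest known reaction types are homolysis-enabled electronic-activation SNAr of 4-fluorophenols with carboxylates (thermal, ferricyanide-initiated, intermolecular) and photoredox cation-radical-accelerated SNAr of fluoro- and alkoxyarenes. The new elements are photocatalytic radical generation, an ortho-F flanked by two OH groups, a phenol nucleophile, and macrocyclisation.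

## Compound list
1 | phenylmagnesium bromide | Br[Mg]c1ccccc1 | starting material
2 | 1,12-dibromododecane | BrCCCCCCCCCCCCBr | starting material
3 | (12-bromododecyl)benzene | BrCCCCCCCCCCCCc1ccccc1 | intermediate
4 | (S)-2-(4-fluorophenyl)oxirane | Fc1ccc(cc1)[C@H]1CO1 | starting material
5 | (R)-1-(4-fluorophenyl)-14-phenyltetradecan-1-ol | Fc1ccc(cc1)[C@H](O)CCCCCCCCCCCCCc1ccccc1 | intermediate
6 | (R)-pentaboryl intermediate: O-Bpin ether of 5 with C-Bpin at C3/C5 of the fluoroarene and C3'/C5' of the terminal phenyl ring (used crude) | CC1(C)OB(OC1(C)C)c1cc(cc(B2OC(C)(C)C(C)(C)O2)c1F)[C@H](OB1OC(C)(C)C(C)(C)O1)CCCCCCCCCCCCCc1cc(cc(c1)B1OC(C)(C)C(C)(C)O1)B1OC(C)(C)C(C)(C)O1 | intermediate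
7 | (R)-2-fluoro-5-[14-(3,5-dihydroxyphenyl)-1-hydroxytetradecyl]benzene-1,3-diol | Oc1cc(cc(O)c1F)[C@H](O)CCCCCCCCCCCCCc1cc(O)cc(O)c1 | intermediate
8 | gravicycle, (R) | Oc1cc2cc(c1)Oc1c(O)cc(cc1O)[C@H](O)CCCCCCCCCCCCC2 | target

## Step count and risks
Total steps: 5. Steps 3 and 4 are telescoped in one flask, so there are four isolations. Longest linear sequence: 5. No separate protecting-group steps are used.

**Steps most likely to fail**

1. **Step 5 (the new step).**
   - Risks:
     - The ring-B radical may not live long enough for a slow macrocyclic SNAr.
     - Proton transfer from the acidic hydroxy-phenoxyl radical to the ring-A phenoxide lowers the population of the reactive pair.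
     - C-attack by the resorcinolate on C4 would give a biaryl.
     - Oligomers may form.
   - Fallback (known chemistry throughout):
     - Run the same assembly from (S)-styrene oxide and 3,5-bis(TBSO)phenylmagnesium bromide.
     - Diborylate ring B and oxidise under buffered conditions.
     - Iodinate C4 between the two free OH groups with I2/NaHCO3 (the 2-iodoresorcinol protocol).
     - Cap those OH groups with BnBr/K2CO3 and free ring A with TBAF.
     - Close the ring by a classical high-dilution Ullmann macro-etherification (CuI, N,N-dimethylglycine, Cs2CO3, dioxane, 100 °C).
     - Finish with H2, Pd/C in neutral EtOAc, which spares the benzylic carbinol.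

2. **Step 3.**
   - Risks: statistical para-borylation of ring A, and an incomplete second borylation next to F.
   - Fallback: give up C–H oxygenation of ring A. Use 3,5-bis(TBSO)phenylmagnesium bromide (from 5-bromoresorcinol, one extra step) in Step 1. Only the two F-flanked C–H bonds then need borylating, and the aryl TBS ethers are cleaved by the NaOH/H2O2 of Step 4 to give 7.

3. **Step 2.**
   - Risks: benzylic attack, or Mg-promoted Meinwald rearrangement of the styrene-type oxide.
   - Fallback: avoid Lewis-acidic organometallics. Convert 3 to the phenyl sulfone with PhSO2Na. Open 4 at CH2 with the α-lithio sulfone (n-BuLi, THF). Remove the sulfonyl group reductively (Mg/MeOH) to reach 5. This adds two steps and gives the same carbon count.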